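The plan disconnects ring B of the ent-labdane decalin at its only ring alkene, C6=C7 (labdane numbering). Ring-closing olefin metathesis of a 1,7-diene forms this cis double bond between the allylic stereocentres C5 and C8 and closes the cyclohexene in one neutral operation, so the base-sensitive β,γ-unsaturated C8 ester never meets an enolising reagent. The precursor is a trans-1,2-disubstituted ring A: C5 carries a vinyl group, C10 a succinate arm in which C9 bears a free carboxyl (the later side-chain anchor) and C8 bears CO2Me and an (E)-propenyl group. All four stereocentres are set in earlier steps by conjugate addition–alkylation and an Ireland–Claisen rearrangement.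

Key step: step 6

Remark: labdane numbering is used throughout (C4 gem-dimethyl, C5/C10 ring fusion, C6=C7 ring alkene, C8 with CO2Me, C9 with the C11–C16 chain); the target is read as the (5R,8S,9R,10S,13E) isomer.

Step 1
Reactants: 1 2,4,4-trimethylcyclohex-2-en-1-one; 2 vinylmagnesium bromide; 3 methyl bromoacetate
Product: 5 methyl 2-[(1S,2R)-1,3,3-trimethyl-6-oxo-2-vinylcyclohexyl]acetate, via magnesium enolate 4 (not isolated)
Conditions: Cu(OTf)2 (5 mol %), chiral N-mesityl-N'-(1-hydroxy-4-methylpentan-2-yl)imidazolinium hexafluorophosphate (carbene ligand precursor, 6 mol %; the enantiomer that gives R at the vinyl-bearing carbon), Et2O, −30 °C; then 3, DMPU, −30 → 23 °C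
Reagents that add atoms: none
Why: Copper-catalysed asymmetric conjugate addition of a Grignard reagent to an α-methyl cyclic enone with alkylation of the magnesium enolate in the same flask; the chiral carbene ligand on copper selects the enone face and sets C5 (R), and the bromoacetate then enters C10 anti to the neighbouring vinyl group, which gives the trans relationship of the two arms.

Step 2
Reactants: 5 methyl 2-[(1S,2R)-1,3,3-trimethyl-6-oxo-2-vinylcyclohexyl]acetate
Product: 8 2-[(1S,2R)-1,3,3-trimethyl-2-vinylcyclohexyl]acetic acid, via potassium keto carboxylate 6 (not isolated), via hydrazone carboxylate 7 (not isolated)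
Conditions: KOH, diethylene glycol–H2O, 110 °C; then N2H4·H2O, 130 °C, distil to 200 °C, under N2; aq HCl
Reagents that add atoms: potassium hydroxide, [K+].[OH-]
Why: Wolff–Kishner reduction in the Huang–Minlon modification; saponifying first turns the ester into a carboxylate that cannot acylate the hydrazone (no dihydropyridazinone), and neither the quaternary C10 nor the non-acidic C5 can epimerise.

Step 3
Reactants: 9 methyl (E)-4-oxopent-2-enoate
Product: 10 methyl (R,E)-4-hydroxypent-2-enoate
Conditions: (S)-2-methyl-CBS-oxazaborolidine (10 mol %), catecholborane, PhMe, −78 °C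
Reagents that add atoms: none
Why: Corey–Bakshi–Shibata reduction, in which the (S)-oxazaborolidine binds the ketone with the alkenyl group as the large substituent and delivers hydride to give the (R)-carbinol, while catecholborane at low temperature avoids 1,4-reduction.

Step 4
Reactants: 8 2-[(1S,2R)-1,3,3-trimethyl-2-vinylcyclohexyl]acetic acid; 10 methyl (R,E)-4-hydroxypent-2-enoate
Product: 11 methyl (R,E)-4-{2-[(1S,2R)-1,3,3-trimethyl-2-vinylcyclohexyl]acetoxy}pent-2-enoate
Conditions: DCC, DMAP (cat.), CH2Cl2, 0 → 23 °C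
Reagents that add atoms: none
Why: Steglich esterification acylates the secondary allylic alcohol without touching its stereocentre or the (E)-enoate; any ester from the minor enantiomer of 8 is a diastereomer and can be removed here or later.

Step 5
Reactants: 11 methyl (R,E)-4-{2-[(1S,2R)-1,3,3-trimethyl-2-vinylcyclohexyl]acetoxy}pent-2-enoate
Product: 14 (2R,3S,E)-3-(methoxycarbonyl)-2-[(1R,2R)-1,3,3-trimethyl-2-vinylcyclohexyl]hex-4-enoic acid, via silyl ketene acetal 12 (not isolated), via trimethylsilyl ester 13 (not isolated)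
Conditions: LiN(SiMe3)2, Me3SiCl, Et3N, PhMe, −78 → 60 °C; 1 M HCl
Reagents that add atoms: none
Why: Ireland–Claisen rearrangement; the amide base with Et3N should enolise the only ester α-CH2 to the E-enolate, trapped in situ as the silyl ketene acetal, and a chair transition state with the carbinol methyl pseudo-equatorial transfers the (R)-carbinol configuration to C8 (S) and forms the (E)-propenyl group, while the enolate geometry sets C9 (R) anti to C8.

Step 6
Reactants: 14 (2R,3S,E)-3-(methoxycarbonyl)-2-[(1R,2R)-1,3,3-trimethyl-2-vinylcyclohexyl]hex-4-enoic acid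
Product: 15 (1R,2S,4aR,8aR)-2-(methoxycarbonyl)-5,5,8a-trimethyl-1,2,4a,5,6,7,8,8a-octahydronaphthalene-1-carboxylic acid
Conditions: second-generation Hoveyda–Grubbs catalyst (5 mol %), 1,4-benzoquinone (10 mol %), PhMe (0.005 M), 80 °C
Reagents that add atoms: none
Why: Ring-closing olefin metathesis: the ruthenium alkylidene loads onto the (E)-propenyl group at C7, and a [2+2]/retro-[2+2] sequence through a ruthenacyclobutane joins C7 to the vinyl carbon C6 and expels propene; the closest known reaction type is diene ring-closing metathesis to cyclohexenes. Ring B closes as a six-membered ring from a 1,7-diene whose two arms sit trans-diequatorial on ring A, so the trans-fused octalin is the strain-free outcome and the new C6=C7 alkene is necessarily cis. No stereocentre is created; C5, C8, C9 and C10 are carried through unchanged because none of them is a reacting alkene carbon. The step needs chemoselectivity and positional fidelity of the new β,γ-unsaturated ester: only two alkenes are present, ruthenium tolerates the acid and ester, and neutral conditions with benzoquinone (which suppresses ruthenium hydride isomerisation) should keep the alkene from moving into conjugation with the C8 ester.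

Step 7
Reactants: 15 (1R,2S,4aR,8aR)-2-(methoxycarbonyl)-5,5,8a-trimethyl-1,2,4a,5,6,7,8,8a-octahydronaphthalene-1-carboxylic acid
Product: 17 methyl (1R,2S,4aR,8aR)-1-formyl-5,5,8a-trimethyl-1,2,4a,5,6,7,8,8a-octahydronaphthalene-2-carboxylate, via acid chloride 16 (not isolated)
Conditions: (COCl)2, DMF (cat.), CH2Cl2, 0 → 23 °C; then LiAlH(Ot-Bu)3, THF, −78 °C
Reagents that add atoms: none
Why: Acid chloride formation followed by partial reduction with the bulky hydride LiAlH(Ot-Bu)3 at −78 °C should stop at the aldehyde, leave the methyl ester and ring alkene untouched, and not epimerise C9 at this temperature.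

Step 8
Reactants: 17 methyl (1R,2S,4aR,8aR)-1-formyl-5,5,8a-trimethyl-1,2,4a,5,6,7,8,8a-octahydronaphthalene-2-carboxylate
Product: 18 methyl (1R,2S,4aR,8aS)-5,5,8a-trimethyl-1-vinyl-1,2,4a,5,6,7,8,8a-octahydronaphthalene-2-carboxylate
Conditions: Zn, CH2Br2, TiCl4, THF–CH2Cl2, 0 → 23 °C
Reagents that add atoms: dibromomethane, BrCBr
Why: Lombardo methylenation is non-basic, so the α-stereocentre C9 of the aldehyde and the β,γ-unsaturated ester at C8 should survive, and esters are inert to the reagent.

Step 9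
Reactants: 19 methyl 4-hydroxybut-2-ynoate
Product: 20 methyl (Z)-4-hydroxy-3-iodobut-2-enoate
Conditions: NaI, AcOH (2 equiv), MeCN, 80 °C
Reagents that add atoms: sodium iodide, [Na+].[I-]
Why: Hydroiodination of a 2-alkynoate by conjugate addition of iodide and anti protonation gives the (Z)-β-iodo enoate (iodine cis to the ester), so the hydroxymethyl group is trans to the ester and cannot lactonise.

Step 10
Reactants: 18 methyl (1R,2S,4aR,8aS)-5,5,8a-trimethyl-1-vinyl-1,2,4a,5,6,7,8,8a-octahydronaphthalene-2-carboxylate; 20 methyl (Z)-4-hydroxy-3-iodobut-2-enoate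
Product: 22 methyl (1R,2S,4aR,8aS)-1-[(E)-3-(hydroxymethyl)-5-methoxy-5-oxopent-3-en-1-yl]-5,5,8a-trimethyl-1,2,4a,5,6,7,8,8a-octahydronaphthalene-2-carboxylate, via alkylborane 21 (not isolated)
Conditions: 9-BBN-H, THF, 23 °C; then 20, Pd(dppf)Cl2 (5 mol %), AsPh3, aq K3PO4, DMF, 23 °C
Reagents that add atoms: none
Why: 9-BBN hydroborates only the terminal vinyl group (the hindered cis ring alkene is far slower), and the B-alkyl Suzuki–Miyaura coupling proceeds with retention at the vinyl iodide, placing the new chain cis to CO2Me and so setting the 13E geometry; the free hydroxyl avoids β-acetoxy elimination from the alkenylpalladium intermediate.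

Step 11
Reactants: 22 methyl (1R,2S,4aR,8aS)-1-[(E)-3-(hydroxymethyl)-5-methoxy-5-oxopent-3-en-1-yl]-5,5,8a-trimethyl-1,2,4a,5,6,7,8,8a-octahydronaphthalene-2-carboxylate
Product: 23 methyl (1R,2S,4aR,8aS)-1-[(E)-3-(acetoxymethyl)-5-methoxy-5-oxopent-3-en-1-yl]-5,5,8a-trimethyl-1,2,4a,5,6,7,8,8a-octahydronaphthalene-2-carboxylate (target)
Conditions: Ac2O, pyridine, DMAP (cat.), CH2Cl2, 0 °C
Reagents that add atoms: acetic anhydride, CC(=O)OC(C)=O
Why: Acetylation of the primary allylic alcohol under weakly basic conditions should not disturb the base-sensitive C8 stereocentre or either alkene.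

Compound list
1 | 2,4,4-trimethylcyclohex-2-en-1-one | CC1=CC(C)(C)CCC1=O | starting material
2 | vinylmagnesium bromide | C=C[Mg]Br | starting material
3 | methyl bromoacetate | COC(=O)CBr | starting material
4 | bromomagnesium (R)-2,4,4-trimethyl-3-vinylcyclohex-1-en-1-olate | C=C[C@@H]1C(C)(C)CCC(O[Mg]Br)=C1C | intermediate
5 | methyl 2-[(1S,2R)-1,3,3-trimethyl-6-oxo-2-vinylcyclohexyl]acetate (acetate arm trans to vinyl) | COC(=O)C[C@]1(C)C(=O)CCC(C)(C)[C@H]1C=C | intermediate
6 | potassium 2-[(1S,2R)-1,3,3-trimethyl-6-oxo-2-vinylcyclohexyl]acetate | [K+].[O-]C(=O)C[C@]1(C)C(=O)CCC(C)(C)[C@H]1C=C | intermediate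
7 | potassium 2-[(1S,2R)-6-hydrazinylidene-1,3,3-trimethyl-2-vinylcyclohexyl]acetate | [K+].[O-]C(=O)C[C@]1(C)C(=NN)CCC(C)(C)[C@H]1C=C | intermediate
8 | 2-[(1S,2R)-1,3,3-trimethyl-2-vinylcyclohexyl]acetic acid | OC(=O)C[C@]1(C)CCCC(C)(C)[C@H]1C=C | intermediate
9 | methyl (E)-4-oxopent-2-enoate | CC(=O)/C=C/C(=O)OC | starting material
10 | methyl (R,E)-4-hydroxypent-2-enoate | C[C@@H](O)/C=C/C(=O)OC | intermediate
11 | methyl (R,E)-4-{2-[(1S,2R)-1,3,3-trimethyl-2-vinylcyclohexyl]acetoxy}pent-2-enoate | C[C@@H](OC(=O)C[C@]1(C)CCCC(C)(C)[C@H]1C=C)/C=C/C(=O)OC | intermediate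
12 | trimethylsilyl ketene acetal of 11, (E)-configured (ring substituent cis to the allylic oxygen) | C[C@@H](O/C(O[Si](C)(C)C)=C\[C@]1(C)CCCC(C)(C)[C@H]1C=C)/C=C/C(=O)OC | intermediate
13 | trimethylsilyl (2R,3S,E)-3-(methoxycarbonyl)-2-[(1R,2R)-1,3,3-trimethyl-2-vinylcyclohexyl]hex-4-enoate | C[Si](C)(C)OC(=O)[C@H]([C@@H](C(=O)OC)/C=C/C)[C@]1(C)CCCC(C)(C)[C@H]1C=C | intermediate
14 | (2R,3S,E)-3-(methoxycarbonyl)-2-[(1R,2R)-1,3,3-trimethyl-2-vinylcyclohexyl]hex-4-enoic acid | OC(=O)[C@H]([C@@H](C(=O)OC)/C=C/C)[C@]1(C)CCCC(C)(C)[C@H]1C=C | intermediate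
15 | (1R,2S,4aR,8aR)-2-(methoxycarbonyl)-5,5,8a-trimethyl-1,2,4a,5,6,7,8,8a-octahydronaphthalene-1-carboxylic acid | OC(=O)[C@@H]1[C@@H](C(=O)OC)C=C[C@@H]2C(C)(C)CCC[C@@]12C | intermediate
16 | methyl (1R,2S,4aR,8aR)-1-(chlorocarbonyl)-5,5,8a-trimethyl-1,2,4a,5,6,7,8,8a-octahydronaphthalene-2-carboxylate | ClC(=O)[C@@H]1[C@@H](C(=O)OC)C=C[C@@H]2C(C)(C)CCC[C@@]12C | intermediate
17 | methyl (1R,2S,4aR,8aR)-1-formyl-5,5,8a-trimethyl-1,2,4a,5,6,7,8,8a-octahydronaphthalene-2-carboxylate | O=C[C@@H]1[C@@H](C(=O)OC)C=C[C@@H]2C(C)(C)CCC[C@@]12C | intermediate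
18 | methyl (1R,2S,4aR,8aS)-5,5,8a-trimethyl-1-vinyl-1,2,4a,5,6,7,8,8a-octahydronaphthalene-2-carboxylate | C=C[C@@H]1[C@@H](C(=O)OC)C=C[C@@H]2C(C)(C)CCC[C@@]12C | intermediate
19 | methyl 4-hydroxybut-2-ynoate | COC(=O)C#CCO | starting material
20 | methyl (Z)-4-hydroxy-3-iodobut-2-enoate | COC(=O)/C=C(\I)CO | intermediate
21 | methyl (1R,2S,4aR,8aS)-1-[2-(9-borabicyclo[3.3.1]nonan-9-yl)ethyl]-5,5,8a-trimethyl-1,2,4a,5,6,7,8,8a-octahydronaphthalene-2-carboxylate | C(CB1C2CCCC1CCC2)[C@@H]1[C@@H](C(=O)OC)C=C[C@@H]2C(C)(C)CCC[C@@]12C | intermediate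
22 | methyl (1R,2S,4aR,8aS)-1-[(E)-3-(hydroxymethyl)-5-methoxy-5-oxopent-3-en-1-yl]-5,5,8a-trimethyl-1,2,4a,5,6,7,8,8a-octahydronaphthalene-2-carboxylate | COC(=O)/C=C(\CC[C@@H]1[C@@H](C(=O)OC)C=C[C@@H]2C(C)(C)CCC[C@@]12C)CO | intermediate
23 | methyl (1R,2S,4aR,8aS)-1-[(E)-3-(acetoxymethyl)-5-methoxy-5-oxopent-3-en-1-yl]-5,5,8a-trimethyl-1,2,4a,5,6,7,8,8a-octahydronaphthalene-2-carboxylate | COC(=O)/C=C(\CC[C@@H]1[C@@H](C(=O)OC)C=C[C@@H]2C(C)(C)CCC[C@@]12C)COC(C)=O | target

Total step count: 11.
Longest linear sequence: 9 steps (steps 1, 2, 4, 5, 6, 7, 8, 10, 11).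

Steps most likely to fail

Step 1. The chiral carbene ligand on copper may discriminate the enone faces poorly with an sp2 Grignard reagent on this α,γ,γ-trisubstituted enone, 1,2-addition may compete, and C-alkylation of the magnesium enolate may be slow. The fallback sets out from 1 and comes back at 8. The addition is run without chiral ligand under chlorosilane acceleration (2, CuBr·SMe2 cat., Me3SiCl, DMPU, THF, −78 °C) to give racemic trimethyl[(2,4,4-trimethyl-3-vinylcyclohex-1-en-1-yl)oxy]silane F1. MeLi (THF, 0 °C) releases the racemic lithium enolate F2, which is alkylated with 3 to the racemic keto ester, that is 5 together with its enantiomer methyl 2-[(1R,2S)-1,3,3-trimethyl-6-oxo-2-vinylcyclohexyl]acetate F3. The conditions of step 2 then give the racemic acid, 8 together with 2-[(1R,2S)-1,3,3-trimethyl-2-vinylcyclohexyl]acetic acid F4. Classical resolution by crystallisation of the 1-phenylethylammonium salt of 8 F5 (the amine is used as whichever enantiomer makes this salt the less soluble one) and acidification returns 8.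

Step 5. The amide base may deprotonate the vinylogous γ-position of the enoate, or add to it, in competition with enolisation of the hindered acetate CH2; incomplete control of enolate geometry would erode C9. The fallback sets out from 8 and comes back at 14. Acid 8 is α-brominated through its dianion (LDA, 2.2 equiv, THF, 0 °C; CBr4, −78 °C) to 2-bromo-2-[(1R,2R)-1,3,3-trimethyl-2-vinylcyclohexyl]acetic acid F6 (both epimers at the bromide carbon). Steglich esterification with 10 gives methyl (R,E)-4-{2-bromo-2-[(1R,2R)-1,3,3-trimethyl-2-vinylcyclohexyl]acetoxy}pent-2-enoate F7. Zinc dust and Me3SiCl in THF at reflux then form the bromozinc enolate F8 regiospecifically from the C–Br bond, without base, and its Reformatsky–Claisen rearrangement should deliver 14 after acidic work-up, with C8 again set by chirality transfer from the carbinol.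

Step 7. The aldehyde may be over-reduced to the primary alcohol, which can lactonise onto the C8 ester, or the acid chloride may cyclise onto the neighbouring ester. The fallback sets out from 15 and comes back at 17. Acid 15 is activated as its mixed isobutyl carbonic anhydride F9 (i-BuOCOCl, N-methylmorpholine, THF, −15 °C) and reduced with NaBH4 (THF–H2O, 0 °C) to methyl (1R,2S,4aR,8aR)-1-(hydroxymethyl)-5,5,8a-trimethyl-1,2,4a,5,6,7,8,8a-octahydronaphthalene-2-carboxylate F10, which is oxidised at once with Dess–Martin periodinane (NaHCO3, CH2Cl2, 0 °C) to 17.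

Further compounds
F1 | step 1 | racemic trimethyl[(2,4,4-trimethyl-3-vinylcyclohex-1-en-1-yl)oxy]silane | C=CC1C(C)(C)CCC(O[Si](C)(C)C)=C1C
F2 | step 1 | racemic lithium 2,4,4-trimethyl-3-vinylcyclohex-1-en-1-olate | C=CC1C(C)(C)CCC(O[Li])=C1C
F3 | step 1 | methyl 2-[(1R,2S)-1,3,3-trimethyl-6-oxo-2-vinylcyclohexyl]acetate | COC(=O)C[C@@]1(C)C(=O)CCC(C)(C)[C@@H]1C=C
F4 | step 1 | 2-[(1R,2S)-1,3,3-trimethyl-2-vinylcyclohexyl]acetic acid | OC(=O)C[C@@]1(C)CCCC(C)(C)[C@@H]1C=C
F5 | step 1 | 1-phenylethylammonium 2-[(1S,2R)-1,3,3-trimethyl-2-vinylcyclohexyl]acetate (amine drawn without its configuration) | CC([NH3+])c1ccccc1.[O-]C(=O)C[C@]1(C)CCCC(C)(C)[C@H]1C=C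
F6 | step 5 | 2-bromo-2-[(1R,2R)-1,3,3-trimethyl-2-vinylcyclohexyl]acetic acid | OC(=O)C(Br)[C@]1(C)CCCC(C)(C)[C@H]1C=C
F7 | step 5 | methyl (R,E)-4-{2-bromo-2-[(1R,2R)-1,3,3-trimethyl-2-vinylcyclohexyl]acetoxy}pent-2-enoate | C[C@@H](OC(=O)C(Br)[C@]1(C)CCCC(C)(C)[C@H]1C=C)/C=C/C(=O)OC
F8 | step 5 | bromozinc enolate of F7 (debrominated) | C[C@@H](OC(O[Zn]Br)=C[C@]1(C)CCCC(C)(C)[C@H]1C=C)/C=C/C(=O)OC
F9 | step 7 | mixed isobutyl carbonic anhydride of 15 | CC(C)COC(=O)OC(=O)[C@@H]1[C@@H](C(=O)OC)C=C[C@@H]2C(C)(C)CCC[C@@]12C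
F10 | step 7 | methyl (1R,2S,4aR,8aR)-1-(hydroxymethyl)-5,5,8a-trimethyl-1,2,4a,5,6,7,8,8a-octahydronaphthalene-2-carboxylate | OC[C@@H]1[C@@H](C(=O)OC)C=C[C@@H]2C(C)(C)CCC[C@@]12C
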